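## Analysis of the target

- Target 16 is a flavanone: ring A (benzo) fused to the dihydropyranone ring C, with ring B on C2.
- C2 is the only stereocentre. With O1 > C1' > C3 > H it is S, so only absolute configuration has to be controlled.
- Ring A carries a single hydroxyl, at C7 (para to C4a, meta to C8a); C5, C6 and C8 are unsubstituted.
- Ring B has a methoxy group at C4' flanked by a prenyl group and an (E)-3-hydroxy-3-methylbut-1-enyl group. The two flanking positions are equivalent by rotation about C2–C1' until they are differentiated.
- The C2–O1 bond is β to the C4 ketone. Base that enolises C3 opens ring C to the 2'-hydroxychalcone, and reclosure racemises C2.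
- The tertiary allylic alcohol ionises in acid, and the prenyl alkene does not survive electrophilic sulfur, peracid or strong acid.
- The difficulty is therefore to set C2 in a ring that opens under base, and to bring in two different, fragile five-carbon chains late.
- The strategy rests on ring A (C4a, C5, C6, C7, C8, C8a): oxygen on C8a and C7 and nothing else is the pattern a 1-methoxy-3-silyloxybutadiene leaves when it adds across C4a=C8a of a dihydropyranone and the adduct aromatises.

## Retrosynthetic reasoning

**16 to 14 and 15.** The aryl–CH2 bond of the prenyl group is cut first. The prenyl alkene is the group least compatible with the earlier chemistry, so it comes last. The forward step is a base-free palladium coupling of the bromide of 14 with stannane 15; it must give the linear isomer and leave C2 alone.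

**14 to 12 and 13.** The aryl–vinyl bond is cut next. The tertiary allylic alcohol is acid-labile and also belongs late. The iodide of 12 reacts before the bromide, so the two positions ortho to the methoxy group are addressed in turn, and 13 supplies the whole chain without prefunctionalisation. The forward step must arylate the terminal alkene carbon, give the E alkene and use only a weak base.

**12 to 9 and 4.** Ring A is removed by cutting C4a–C5 and C8–C8a. This leaves a monocyclic pyranone whose stereocentre comes from an aldehyde addition, and avoids a reversible asymmetric oxa-Michael closure. The forward reaction must place the silyloxy carbon of 4 at C7 and aromatise without base. The sulfur in 9 is carried as a sulfoxide: after cycloaddition it sits on quaternary C4a, whose neighbours never become α to a carbonyl, so a sulfonyl group would have no E1cB exit and forcing it out would need base that opens ring C. A sulfinyl group leaves by thermal syn elimination with C8a–H, which the cis ring fusion puts on the same face.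

**9 to 8 to 6.** The S–O bond and then the C5–S bond are cut. C5 of 6 is the nucleophilic carbon of a vinylogous ester, so sulfur is attached by an electrophilic sulfur reagent and one oxygen is added by a peracid. The halogens on ring B are inert to both, which is why they are carried in place of the side chains.

**6 to 3 and 4.** C2–C3 and O1–C6 are cut, a hetero-Diels–Alder disconnection that uses diene 4 a second time. The forward reaction must add to one face of aldehyde 3 under a chiral titanium Lewis acid, setting C2.

**3 to 2 to 1.** The O–CH3 bond and the C–I bond are cut. In 1 the phenol directs iodination into its only free ortho position, giving two different halogens, and the methyl ether is the one the target needs.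

## Alternatives that were turned down

**Alternative 1: three-component flavone assembly, then reduction.**
- Disconnection: C4a–C4, C4–C3 and O1–C2, back to iodophenol A2, ring B alkyne A3 and a carbonylation carbon.
- Key step: palladium-catalysed carbonylative Sonogashira-type coupling with 6-endo closure to flavone A1.
- For: highly convergent; ring B is finished before coupling; no base-sensitive C2–O1 bond exists until the end. On these points it is stronger than the chosen route.
- Against: A1 has no stereocentre. C2 would have to come from enantioselective conjugate reduction of a tetrasubstituted vinylogous ester carbon in the presence of the prenyl and styrenyl alkenes, with over-reduction at C4 as a further risk. The closure can also go 5-exo to an aurone.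
- Comparison: the chosen route sets C2 by a carbonyl addition at the outset and never reduces anything next to the alkenes.

**Alternative 2: ortho-quinone methide cycloaddition with a styrene.**
- Disconnection: C3–C4 and O1–C2, back to acetal A5 and styrene A6.
- Key step: a chiral Brønsted acid ionises A5 to a 4-methoxy ortho-quinone methide that adds A6 to give flavan A4.
- For: ring A comes ready-made, which is stronger than building a benzene ring; the halogens are kept, so the same endgame applies.
- Against: in A6 the methoxy group is twisted out of conjugation by two ortho halogens, so the styrene is a poor donor for a cationic cycloaddition. Facial control by a counter-anion is less secure than a chelated aldehyde addition. A4 is at the flavan oxidation level, so C4 must be unmasked and oxidised and the silyl group removed, and the C4 stereocentre is wasted.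
- Comparison: the chosen route delivers the C4 ketone and the free C7 hydroxyl directly, without protecting groups.

**Alternative 3: enantioselective hydroacylation of an aryl enol ether.**
- Disconnection: C4–C3, back to aldehyde A8.
- Key step: a cationic rhodium–bisphosphine catalyst adds the aldehyde C–H across the 1-arylvinyl ether, giving flavanone A7.
- For: atom-economical, and C2 is set catalytically in the ring-forming event; on this point it is stronger.
- Against: six-membered closure onto an electron-rich 1,1-disubstituted enol ether competes with decarbonylation. The prenyl and styrenyl alkenes are open to the rhodium hydride. A8 needs an O-(1-arylvinyl) ether of a salicylaldehyde, which is awkward to make, and two silyl groups must be put on and taken off.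
- Comparison: the chosen route reaches its precursor in five conventional steps and keeps both alkenes away from any metal hydride.

Key step: step 6

Assumption: (S)-BINOL is taken to expose the Si face of aldehyde 3, as in the related titanium–BINOL allylation of aryl aldehydes; if the sense is opposite, (R)-BINOL is used and nothing else changes.

## Route

Step 1
Reactants: 1 3-bromo-4-hydroxybenzaldehyde
Product: 2 3-bromo-4-hydroxy-5-iodobenzaldehyde
Conditions: NIS, TsOH (cat.), MeCN, 23 °C
Reagents that add atoms: N-iodosuccinimide, O=C1CCC(=O)N1I
Why: Electrophilic aromatic iodination; the phenol directs to its only free ortho position and the aldehyde deactivates the others.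

Step 2
Reactants: 2 3-bromo-4-hydroxy-5-iodobenzaldehyde
Product: 3 3-bromo-5-iodo-4-methoxybenzaldehyde
Conditions: MeI, K2CO3, DMF, 23 °C
Reagents that add atoms: iodomethane, CI
Why: Williamson O-methylation of an acidic, doubly ortho-halogenated phenol; the methyl ether is the C4' methoxy group of the target.

Step 3
Reactants: 3 3-bromo-5-iodo-4-methoxybenzaldehyde; 4 (E)-1-methoxy-3-(trimethylsilyloxy)buta-1,3-diene
Product: 6 (S)-2-(3-bromo-5-iodo-4-methoxyphenyl)-2,3-dihydro-4H-pyran-4-one, via silyl aldol adduct 5 (not isolated)
Conditions: (S)-BINOL (20 mol %), Ti(O-i-Pr)4 (10 mol %), 4 Å MS, Et2O, −20 °C; then TFA, CH2Cl2, 0 °C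
Reagents that add atoms: none
Why: Titanium–BINOL-catalysed Mukaiyama aldol addition followed by acid cyclisation (formal hetero-Diels–Alder reaction); the chiral titanium complex exposes the Si face of the aldehyde and so sets C2 as S. TFA then closes the ring by oxa-Michael addition with loss of the methoxy and silyl groups.

Step 4
Reactants: 6 (S)-2-(3-bromo-5-iodo-4-methoxyphenyl)-2,3-dihydro-4H-pyran-4-one
Product: 8 (S)-2-(3-bromo-5-iodo-4-methoxyphenyl)-5-(phenylthio)-2,3-dihydro-4H-pyran-4-one, via chloro sulfide 7 (not isolated)
Conditions: PhSCl (from PhSSPh, SO2Cl2), CH2Cl2, −78 °C; then Et3N, −78 → 0 °C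
Reagents that add atoms: benzenesulfenyl chloride, ClSc1ccccc1
Why: Electrophilic α-sulfenylation of a vinylogous ester: C5 attacks sulfur, chloride caps C6, and Et3N removes HCl through the now acidic C5–H. Ring B is deactivated by its halogens, and the brief cold base exposure should leave C2 untouched.

Step 5
Reactants: 8 (S)-2-(3-bromo-5-iodo-4-methoxyphenyl)-5-(phenylthio)-2,3-dihydro-4H-pyran-4-one
Product: 9 (2S)-2-(3-bromo-5-iodo-4-methoxyphenyl)-5-(phenylsulfinyl)-2,3-dihydro-4H-pyran-4-one, both epimers at sulfur
Conditions: mCPBA (1.0 equiv), CH2Cl2, −78 → −30 °C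
Reagents that add atoms: mCPBA, OOC(=O)c1cccc(Cl)c1
Why: Sulfide-to-sulfoxide oxidation with one equivalent of peracid at low temperature, which should be faster than attack on the aryl iodide or the electron-poor enone. The sulfur stereocentre is not controlled and need not be, since sulfur is excised in step 6.

Step 6
Reactants: 9 (2S)-2-(3-bromo-5-iodo-4-methoxyphenyl)-5-(phenylsulfinyl)-2,3-dihydro-4H-pyran-4-one; 4 (E)-1-methoxy-3-(trimethylsilyloxy)buta-1,3-diene
Product: 12 (S)-2-(3-bromo-5-iodo-4-methoxyphenyl)-7-hydroxychroman-4-one, via cycloadduct 10 (not isolated), via sulfinyl enone 11 (not isolated)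
Conditions: 4 (3 equiv), ZnCl2 (20 mol %), THF, 0 → 23 °C; TFA, CH2Cl2, 0 °C; then toluene, 75 °C
Reagents that add atoms: none
Why: Diels–Alder reaction of a sulfinyl-activated enone with a 1-alkoxy-3-silyloxybutadiene, followed by sulfoxide syn elimination and aromatisation, is the known reaction type this step rests on. ZnCl2 chelates the C4 carbonyl and sulfinyl oxygens of 9, and the CH2 terminus of 4 (largest HOMO coefficient) bonds to C6 of the pyranone (β-carbon of both acceptors, future C8a) while the methoxy-bearing terminus bonds to C5 (future C4a), so the silyloxy carbon becomes C7. Ring A closes in this (4+2) mode, concerted but asynchronous or at the limit by Michael addition and 6-endo closure, giving cis-fused 10 with C8–C8a and C4a–C5 formed. TFA is added before any heating so that the silyl enol ether ionises the allylic C5–OMe bond and collapses to enone 11, which removes C5–H, the only hydrogen that could compete with C8a–H in the elimination. At 75 °C the sulfinyl group on C4a, held cis to C8a–H by the ring fusion, should leave as PhSOH through the five-membered syn-elimination transition state, and the resulting cyclohexa-2,4-dienone tautomerises to phenol 12. A sulfoxide is used and not a sulfone because C4a is quaternary and its neighbours never become α to a carbonyl, so sulfinate would have no E1cB exit, whereas the sulfoxide needs no base. No new stereocentre survives (C4a, C5 and C8a become sp2 and sulfur is lost), so facial and endo/exo selectivity are immaterial; the only selectivity needed is the regiochemistry, secured by the matched polarisation of 4 and 9. C2 is a spectator, since nothing in the sequence is basic enough to enolise C3.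

Step 7
Reactants: 12 (S)-2-(3-bromo-5-iodo-4-methoxyphenyl)-7-hydroxychroman-4-one; 13 2-methylbut-3-en-2-ol
Product: 14 (S)-2-[3-bromo-5-((E)-3-hydroxy-3-methylbut-1-en-1-yl)-4-methoxyphenyl]-7-hydroxychroman-4-one
Conditions: Pd(OAc)2 (5 mol %), Bu4NCl, NaHCO3, DMF, 55 °C
Reagents that add atoms: none
Why: Mizoroki–Heck reaction under ligand-free phase-transfer conditions; oxidative addition should occur at C–I well below the temperature needed for C–Br. The carbinol carbon has no hydrogen, so β-hydride elimination can only give the conjugated E alkene, and NaHCO3 is weak enough that C3 should not be enolised.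

Step 8
Reactants: 14 (S)-2-[3-bromo-5-((E)-3-hydroxy-3-methylbut-1-en-1-yl)-4-methoxyphenyl]-7-hydroxychroman-4-one; 15 tributyl(3-methylbut-2-en-1-yl)stannane
Product: 16 (S)-7-hydroxy-2-[3-((E)-3-hydroxy-3-methylbut-1-en-1-yl)-4-methoxy-5-(3-methylbut-2-en-1-yl)phenyl]chroman-4-one
Conditions: Pd(PPh3)4 (10 mol %), DMF, 100 °C
Reagents that add atoms: none
Why: Migita–Kosugi–Stille coupling of the aryl bromide under neutral conditions; reductive elimination at the unsubstituted allyl terminus should give the linear prenyl arene. The absence of base protects C2 and prevents Heck reaction of the styrenyl alkene.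

## Compound list

1 | 3-bromo-4-hydroxybenzaldehyde | O=Cc1ccc(O)c(Br)c1 | starting material
2 | 3-bromo-4-hydroxy-5-iodobenzaldehyde | O=Cc1cc(Br)c(O)c(I)c1 | intermediate
3 | 3-bromo-5-iodo-4-methoxybenzaldehyde | COc1c(Br)cc(C=O)cc1I | intermediate
4 | (E)-1-methoxy-3-(trimethylsilyloxy)buta-1,3-diene | CO/C=C/C(=C)O[Si](C)(C)C | starting material
5 | (S,E)-5-(3-bromo-5-iodo-4-methoxyphenyl)-1-methoxy-5-(trimethylsilyloxy)pent-1-en-3-one | CO/C=C/C(=O)C[C@H](O[Si](C)(C)C)c1cc(Br)c(OC)c(I)c1 | intermediate
6 | (S)-2-(3-bromo-5-iodo-4-methoxyphenyl)-2,3-dihydro-4H-pyran-4-one | O=C1C[C@@H](c2cc(Br)c(OC)c(I)c2)OC=C1 | intermediate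
7 | (2S)-2-(3-bromo-5-iodo-4-methoxyphenyl)-6-chloro-5-(phenylthio)tetrahydro-4H-pyran-4-one | O=C1C[C@@H](c2cc(Br)c(OC)c(I)c2)OC(Cl)C1Sc1ccccc1 | intermediate
8 | (S)-2-(3-bromo-5-iodo-4-methoxyphenyl)-5-(phenylthio)-2,3-dihydro-4H-pyran-4-one | O=C1C[C@@H](c2cc(Br)c(OC)c(I)c2)OC=C1Sc1ccccc1 | intermediate
9 | (2S)-2-(3-bromo-5-iodo-4-methoxyphenyl)-5-(phenylsulfinyl)-2,3-dihydro-4H-pyran-4-one, both epimers at sulfur | O=C1C[C@@H](c2cc(Br)c(OC)c(I)c2)OC=C1S(=O)c1ccccc1 | intermediate
10 | (2S)-2-(3-bromo-5-iodo-4-methoxyphenyl)-5-methoxy-4a-(phenylsulfinyl)-7-(trimethylsilyloxy)-2,3,4a,5,8,8a-hexahydro-4H-chromen-4-one, cis ring fusion | COC1C=C(O[Si](C)(C)C)CC2O[C@H](c3cc(Br)c(OC)c(I)c3)CC(=O)C12S(=O)c1ccccc1 | intermediate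
11 | (2S)-2-(3-bromo-5-iodo-4-methoxyphenyl)-4a-(phenylsulfinyl)-2,3,8,8a-tetrahydro-4H-chromene-4,7(4aH)-dione | O=C1C=CC2(S(=O)c3ccccc3)C(=O)C[C@@H](c3cc(Br)c(OC)c(I)c3)OC2C1 | intermediate
12 | (S)-2-(3-bromo-5-iodo-4-methoxyphenyl)-7-hydroxychroman-4-one | COc1c(I)cc([C@@H]2CC(=O)c3ccc(O)cc3O2)cc1Br | intermediate
13 | 2-methylbut-3-en-2-ol | C=CC(C)(C)O | starting material
14 | (S)-2-[3-bromo-5-((E)-3-hydroxy-3-methylbut-1-en-1-yl)-4-methoxyphenyl]-7-hydroxychroman-4-one | COc1c(/C=C/C(C)(C)O)cc([C@@H]2CC(=O)c3ccc(O)cc3O2)cc1Br | intermediate
15 | tributyl(3-methylbut-2-en-1-yl)stannane | CCCC[Sn](CCCC)(CCCC)CC=C(C)C | starting material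
16 | (S)-7-hydroxy-2-[3-((E)-3-hydroxy-3-methylbut-1-en-1-yl)-4-methoxy-5-(3-methylbut-2-en-1-yl)phenyl]chroman-4-one | COc1c(/C=C/C(C)(C)O)cc([C@@H]2CC(=O)c3ccc(O)cc3O2)cc1CC=C(C)C | target

## Step count and risks

Total steps: 8. Longest linear sequence: 8 steps, from 1 to 16.

**Step 6 (key step).** Compound 9 is a push–pull alkene: O1 donates into the double bond that the ketone and sulfoxide activate, so cycloaddition may be slow at temperatures where 10 survives. If heat is needed before the acid treatment, syn elimination can start in 10 itself, where the allylic C5–H competes with C8a–H and leads to a diene that cannot aromatise. Once the C7 ketone of 11 is unmasked, β-elimination of O1 from C8a (opening of ring C) and [2,3]-shift of the allylic sulfoxide to a sulfenate can also divert material. A more reactive 1-amino-3-silyloxydiene would address the first problem without changing the approach. The fallback takes ring A from a resorcinol instead. It sets out from 3: Claisen–Schmidt condensation with 2,4-dihydroxyacetophenone (KOH, EtOH/H2O, 23 °C) should give the chalcone (E)-3-(3-bromo-5-iodo-4-methoxyphenyl)-1-(2,4-dihydroxyphenyl)prop-2-en-1-one F1. NaOAc in refluxing EtOH should close it to the racemic flavanone 2-(3-bromo-5-iodo-4-methoxyphenyl)-7-hydroxychroman-4-one F2. Preparative chromatography on a chiral stationary phase then gives 12, where the fallback rejoins the route. The unwanted (R)-2-(3-bromo-5-iodo-4-methoxyphenyl)-7-hydroxychroman-4-one F3 is re-equilibrated to F2 under the same NaOAc conditions and recycled.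

**Step 3.** Enantioselectivity may erode through a background addition catalysed by achiral titanium alkoxide or silyl species, or the facial sense may be opposite to the one assumed. The fallback sets C2 by enamine catalysis, starting from 3. A D-proline-catalysed aldol reaction with acetone (DMSO, 23 °C) should give (S)-4-(3-bromo-5-iodo-4-methoxyphenyl)-4-hydroxybutan-2-one F4. Formylation of the methyl ketone (LiN(SiMe3)2, 2.2 equiv, ethyl formate, THF, −78 °C) should give (S)-5-(3-bromo-5-iodo-4-methoxyphenyl)-5-hydroxy-3-oxopentanal F5, and TFA in CH2Cl2 closes it with loss of water to 6, where the route resumes.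

**Step 7.** The base may enolise C3 and open ring C by expulsion of the O1 phenoxide, so that C2 partly racemises; insertion at the bromide is a lesser concern. The fallback removes the base. Radical hydrostannylation of 2-methylbut-3-yn-2-ol (Bu3SnH, AIBN, 80 °C) should give (E)-2-methyl-4-(tributylstannyl)but-3-en-2-ol F6. Stille coupling of F6 with the iodide of 12 (Pd2(dba)3, AsPh3, CuI, DMF, 40 °C) should give 14 directly.

**Step 8.** Allylic transposition during transmetallation or reductive elimination may give the branched 1,1-dimethylallyl isomer. Oxidative addition into the electron-rich ortho-alkoxy bromide may be slow, and the prenyl alkene may migrate into conjugation at 100 °C. The fallback sets out from 14. Stille coupling with allyltributylstannane (Pd(PPh3)4, DMF, 100 °C), which has no regiochemical ambiguity, should give (S)-2-[3-allyl-5-((E)-3-hydroxy-3-methylbut-1-en-1-yl)-4-methoxyphenyl]-7-hydroxychroman-4-one F7. Cross-metathesis with 2-methylbut-2-ene (second-generation Grubbs catalyst, CH2Cl2, 40 °C) then gives 16; the hindered styrenyl alkene should react more slowly than the terminal allyl group.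

## Further compounds

F1 | step 6 | (E)-3-(3-bromo-5-iodo-4-methoxyphenyl)-1-(2,4-dihydroxyphenyl)prop-2-en-1-one | COc1c(Br)cc(/C=C/C(=O)c2ccc(O)cc2O)cc1I
F2 | step 6 | racemic 2-(3-bromo-5-iodo-4-methoxyphenyl)-7-hydroxychroman-4-one | COc1c(I)cc(C2CC(=O)c3ccc(O)cc3O2)cc1Br
F3 | step 6 | (R)-2-(3-bromo-5-iodo-4-methoxyphenyl)-7-hydroxychroman-4-one | COc1c(I)cc([C@H]2CC(=O)c3ccc(O)cc3O2)cc1Br
F4 | step 3 | (S)-4-(3-bromo-5-iodo-4-methoxyphenyl)-4-hydroxybutan-2-one | CC(=O)C[C@H](O)c1cc(Br)c(OC)c(I)c1
F5 | step 3 | (S)-5-(3-bromo-5-iodo-4-methoxyphenyl)-5-hydroxy-3-oxopentanal | O=CCC(=O)C[C@H](O)c1cc(Br)c(OC)c(I)c1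
F6 | step 7 | (E)-2-methyl-4-(tributylstannyl)but-3-en-2-ol | CCCC[Sn](CCCC)(CCCC)/C=C/C(C)(C)O
F7 | step 8 | (S)-2-[3-allyl-5-((E)-3-hydroxy-3-methylbut-1-en-1-yl)-4-methoxyphenyl]-7-hydroxychroman-4-one | COc1c(/C=C/C(C)(C)O)cc([C@@H]2CC(=O)c3ccc(O)cc3O2)cc1CC=C
A1 | alternative 1 | 2-[3-((E)-3-hydroxy-3-methylbut-1-en-1-yl)-4-methoxy-5-(3-methylbut-2-en-1-yl)phenyl]-7-(triisopropylsilyloxy)-4H-chromen-4-one | COc1c(/C=C/C(C)(C)O)cc(-c2cc(=O)c3ccc(O[Si](C(C)C)(C(C)C)C(C)C)cc3o2)cc1CC=C(C)C
A2 | alternative 1 | 2-iodo-5-(triisopropylsilyloxy)phenol | Oc1cc(O[Si](C(C)C)(C(C)C)C(C)C)ccc1I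
A3 | alternative 1 | (E)-4-[5-ethynyl-2-methoxy-3-(3-methylbut-2-en-1-yl)phenyl]-2-methylbut-3-en-2-ol | COc1c(/C=C/C(C)(C)O)cc(C#C)cc1CC=C(C)C
A4 | alternative 2 | (2S,4S)-2-(3-bromo-5-iodo-4-methoxyphenyl)-4-methoxy-7-(triisopropylsilyloxy)chromane | CO[C@H]1C[C@@H](c2cc(Br)c(OC)c(I)c2)Oc2cc(O[Si](C(C)C)(C(C)C)C(C)C)ccc21
A5 | alternative 2 | 2-(dimethoxymethyl)-5-(triisopropylsilyloxy)phenol | COC(OC)c1ccc(O[Si](C(C)C)(C(C)C)C(C)C)cc1O
A6 | alternative 2 | 1-bromo-5-ethenyl-3-iodo-2-methoxybenzene | COc1c(Br)cc(C=C)cc1I
A7 | alternative 3 | (S)-7-(tert-butyldimethylsilyloxy)-2-[4-methoxy-3-(3-methylbut-2-en-1-yl)-5-((E)-3-methyl-3-(triethylsilyloxy)but-1-en-1-yl)phenyl]chroman-4-one | COc1c(/C=C/C(C)(C)O[Si](CC)(CC)CC)cc([C@@H]2CC(=O)c3ccc(O[Si](C)(C)C(C)(C)C)cc3O2)cc1CC=C(C)C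
A8 | alternative 3 | 4-(tert-butyldimethylsilyloxy)-2-{1-[4-methoxy-3-(3-methylbut-2-en-1-yl)-5-((E)-3-methyl-3-(triethylsilyloxy)but-1-en-1-yl)phenyl]vinyloxy}benzaldehyde | O=Cc1ccc(O[Si](C)(C)C(C)(C)C)cc1OC(=C)c1cc(CC=C(C)C)c(OC)c(/C=C/C(C)(C)O[Si](CC)(CC)CC)c1
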